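A small charge of substrate, 0.033 M, goes into each new flask, half of what elm held. The question is which temperature history leaves the best share of target at 20 min.

| flask | substrate | temperature | remark | time |
|---|---|---|---|---|
| birch | 0.017 M | −10 °C | run made earlier |  |
| elm | 0.066 M | 25 °C | run made earlier |  |
| delta | 0.033 M | 55 °C |  | 20 min |
| alpha | 0.033 M |  | at 55 °C until 4.0 min, from then on at −5 °C | 20 min |
| epsilon | 0.033 M | 25 °C |  | 20 min |
| beta | 0.033 M | −5 °C |  | 20 min |

| run | time / min | target / % | isomer of the product / % | over-reaction product / % |
|---|---|---|---|---|
| birch | 60.0 | 18.2 | 69.8 | 1.3 |
| birch | 180 | 33.2 | 58.6 | 1.5 |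
| birch | 300 | 36.9 | 53.8 | 4.1 |
| birch | 480 | 38.9 | 48.9 | 5.9 |
| elm | 12.0 | 24.3 | 43.0 | 20.3 |
| elm | 40.0 | 13.9 | 23.8 | 55.4 |
| elm | 50.0 | 10.6 | 18.9 | 64.3 |
| elm | 80.0 | 6.4 | 10.3 | 81.2 |

(scatter of a reading: 0.5 percentage points)

* the flask that comes out highest in share of target in all that became target or isomer of the product or over-reaction product, or "all alike" when all lie within 1.5 percentage points (delta / alpha / epsilon / beta / all alike)
* share of target in all that became target or isomer of the product or over-reaction product, delta
* share of target in all that became target or isomer of the product or over-reaction product, alpha
* share of target in all that became target or isomer of the product or over-reaction product, epsilon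
* share of target in all that became target or isomer of the product or over-reaction product, beta

- for target the crystals are counted in
- as a solid, counted per litre of solution: crystals
- steps thought possible: substrate <-> target; target <-> isomer of the product; isomer of the product <-> substrate; target -> over-reaction product; crystals <-> target

The first rung is the exchange among substrate, target and isomer of the product. In elm, target over isomer reads 0.565 at 12.0 min and 0.561 at 50.0 min, so in elm this exchange behaves as a pre-equilibrium from the first reading on. Crystals are counted in target, and that ratio shows no rise in elm, at twice the new charge. In elm the three species are taken as one pool. At the first elm reading target is 30.5% of it, and substrate, the part missing from the balance, is 15.6%.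

The next rung is the leak of that pool to over-reaction product. Its measure is the drain constant, the fraction of the pool lost per minute, 0.0212 /min, read between the first and last elm readings. Its half-life, 32.7 min, is longer than 20 min.

Taking the steps as first order, elm's percentages serve for epsilon at the same temperature. From the first elm reading the pool falls to 67.2% at 20 min. That puts over-reaction product at 32.8% and the share of target in epsilon at 22.9%.

Birch reads a drain of 1.52 × 10⁻⁴ /min, a rough value given the scatter, and its share of target is still climbing. Scaled evenly per degree, with the exchange taken to speed up like the drain, beta runs 2.02 times as fast as birch. So 20 min in beta is worth 40.5 min of birch, short of the reading at 60.0 min, where the share reads 20.4%. This reckoning puts beta below epsilon. Scaled the same way, the pool's half-life at 55 °C reckons to 0.474 min, shorter than 4.0 min, so in this rough reckoning over-reaction product takes over in delta and alpha by that time.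

The forecast names epsilon, with 23% there, 16% in beta, 4% in alpha and 0.2% in delta, on the ground that “target and isomer are equilibrated at 25 °C”.

The flasks give 23.4% in epsilon, 18.0% in beta, 3.19% in alpha and 0% in delta, so epsilon comes out highest.

    substrate ⇌ target (K = 2.30, k = 0.00780 /s, Ea = 85.0 kJ/mol, ΔH = −21.0 kJ/mol)
    target ⇌ isomer of the product (K = 1.60, k = 0.00770 /s, Ea = 86.0 kJ/mol, ΔH = 5.00 kJ/mol)
    isomer of the product ⇌ substrate (k = 0.00720 /s, Ea = 81.0 kJ/mol)
    target → over-reaction product (k = 0.00110 /s, Ea = 96.0 kJ/mol)
    crystals ⇌ target, rate k5*(cs5 - [target]) while solid is left; crystals form when [target] > cs5 (solubility = 29.0 mM, k = 0.0640 /s)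
    (constants at 25 °C)

In epsilon, substrate and target relax by their own step, both ways together, with a half-life of 1.03 min, short against 20 min, while the loss of target to over-reaction product runs at 0.14 of its forward loss to isomer of the product. Epsilon holds 32.9% of over-reaction product at 20.0 min. Carried on from there, the drain constant of 0.0212 /min gives 45.7% at 30 min, and epsilon read at that time holds 45.5%.

(The earlier runs and the new flask were computed with constants of no real substance; noise was put on by code.)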